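The numbers in the tables come from a simulation with made-up constants; scatter was added.

At 75 h, 75.8% of the starting material charged to the eta run has still not appeared as product, and I want to know how soon such a flask stalls.

| flask | starting material | free catalyst | product | time |
|---|---|---|---|---|
| eta | 0.120 M | 6.00 × 10⁻⁴ M |  |  |
| zeta | 0.0720 M | 6.00 × 10⁻⁴ M |  |  |
| beta | 0.120 M | 0.00120 M |  |  |
| gamma | 0.120 M | 6.00 × 10⁻⁴ M | 0.0360 M |  |
| epsilon | 0.480 M | 6.00 × 10⁻⁴ M |  | 75 h |

| run | time / h | [product] / M |
|---|---|---|
| eta run | 3.0 | 0.0046 |
| eta run | 5.7 | 0.0085 |
| eta run | 11 | 0.0138 |
| eta run | 21 | 0.0207 |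
| eta run | 39 | 0.0253 |
| eta run | 75 | 0.0290 |
| zeta run | 3.0 | 0.0027 |
| zeta run | 5.7 | 0.0054 |
| zeta run | 11 | 0.0080 |
| zeta run | 21 | 0.0111 |
| zeta run | 39 | 0.0154 |
| zeta run | 75 | 0.0174 |
| beta run | 3.0 | 0.0097 |
| beta run | 5.7 | 0.0163 |
| beta run | 11 | 0.0229 |
| beta run | 21 | 0.0306 |
| beta run | 39 | 0.0368 |
| beta run | 75 | 0.0405 |
| gamma run | 3.0 | 0.0418 |
| gamma run | 5.7 | 0.0467 |
| gamma run | 11 | 0.0513 |
| gamma run | 21 | 0.0568 |
| gamma run | 39 | 0.0599 |
| gamma run | 75 | 0.0636 |

(standard deviation of a reading: 0.001 M)

- Overall: starting material -> product, with free catalyst as catalyst.
- Constant volume, constant temperature.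
- What is held in complexes is read along with the free species.
- An order is taken over about fifteen percent of the charge, up and down.

- order of the initial rate in [free catalyst], near the charge of the eta run, the rate being that where two percent of its starting material are product
- order of the initial rate in [starting material], near the charge of the eta run, the rate being that where two percent of its starting material are product (one fixed amount of product, the same in the runs compared)
- product in the epsilon run at 75 h, as a share of the starting material charged

I read two things from each of the eta, zeta and beta runs. X is the share of the charge that is product at 75 h, and a is the early fractional rate, a pseudo-first-order constant taken as the share made by 5.7 h divided by that time. For the eta run, X is 24.2% and a is 0.0124 h⁻¹. If the rate fades exponentially, the gap to X shrinks by a factor of two in T = 0.693 X/a, the stall half-life 13.5 h.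

| Run | X | a | T |
|---|---|---|---|
| eta | 24.2% | 0.0124 h⁻¹ | 13.5 h |
| zeta | 24.2% | 0.0132 h⁻¹ | 12.7 h |
| beta | 33.8% | 0.0238 h⁻¹ | 9.82 h |

The eta run has a ladder of time scales. At the pace a, about 1.61 h give the two percent at which the orders are asked, and there the curve is still close to a straight line. Next comes T, where the curve bends. Last comes 80.6 h, the time the early pace needs to turn the whole charge. T is shorter than that, so on this reckoning the eta run stalls before its charge has turned.

The zeta run, with its lower charge, reads a T of 12.7 h against 13.5 h and the same X, so I carry X to the epsilon run. Taking the T of the eta run, by 75 h the epsilon run has had 5.56 half-lives, which leaves 2.13% of the gap open, and I commit to about 24.2%. Chords to 5.7 h give me orders of 0.939 in free catalyst and 0.888 in starting material.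

The forecast gives 1.03 for the order in free catalyst, 0.95 for the order in starting material and 23% for the epsilon run: its orders are higher than mine and its share is lower. Its ground, speaking of starting material: “the stall does not depend on its level”.

The flask gives 1.0 for the order in free catalyst, 1.0 for the order in starting material and 23.2% for the epsilon run at 75 h.

    free catalyst + starting material ⇌ catalyst-substrate complex, settled at all times (1.110 M⁻¹)
    catalyst-substrate complex → product + free catalyst (28.76 h⁻¹)
    2 free catalyst → 2 spent catalyst (56.52 M⁻¹ h⁻¹)
    starting material → decomposed substrate (0.02624 h⁻¹)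

The epsilon run stands at 23.2% at 75 h because free catalyst turns to spent catalyst while starting material turns to decomposed substrate. The share of the forecast goes wrong if either path is taken away: the epsilon run then gives 35.1% at 75 h without the catalyst path, or 40.2% without the decomposition path. Carried to the beta run, its T of 9.82 h and X of 33.8% put a quarter of the charge at 19.1 h, and the beta run reaches it at 18.8 h.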